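**Plan**
1. Cuts: the two C4–C8 interflavan bonds, giving an upper epicatechin gallate electrophile, a middle epigallocatechin gallate unit and a lower catechin gallate nucleophile. In the middle unit the O1–C2 and C3–O(galloyl) bonds are cut next, then the C4–C4a bond.
2. Enabling feature: in the middle unit the ring oxygen O1 (on C2) and the galloyl oxygen (on C3) are vicinal. Ring C (O1, C2, C3, C4, C4a, C8a) can therefore come from a 2,3-dihydrobenzofuran ring (O1, C3, C4, C4a, C8a) that carries C2 outside the ring as a benzylic sulfonate: O1 shifts from C3 to C2 through an oxiranium ion while the gallate enters at C3.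
3. Forward order: Friedel–Crafts allylation joins ring A and ring B; epoxidation; 5-exo closure to the dihydrobenzofuran; carbinol inversion by oxidation/reduction; ring expansion with gallate (ring C); C4 oxidation; coupling to the catechin gallate unit; coupling with the 8-bromo epicatechin gallate electrophile; hydrogenolysis.
4. Helpers: ring B of the middle unit is carried as its tris(benzyl carbonate) so that C2 is electron-poor in the ring expansion, and C8 of the upper unit carries a bromine cap. Both leave in the final hydrogenolysis.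
5. Stereochemistry: upper and lower units come from (−)-epicatechin and (+)-catechin. Middle C3 comes from the Shi epoxidation (inverted in the 5-exo closure and again in the ring expansion); middle C2 from a Felkin–Anh reduction followed by inversion in the ring expansion. Both C4 centres arise by attack anti to the 3-O-galloyl group.

Key step: step 10

Abbreviations: Bn = benzyl, TBS = tert-butyldimethylsilyl, Cbz = benzyloxycarbonyl. Flavan numbering (O1, C2, C3, C4, C4a, C8a) is used in the Why lines.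

Assumption: the D-fructose-derived Shi ketone is taken to give the (R,R)-epoxide from the E-alkene, as with other trans-β-alkylstyrenes; the enantiomeric ketone would be used if the sense proved opposite.

**Route**

Step 1
Reactants: 1 3,4,5-trihydroxybenzaldehyde
Product: 2 3,4,5-tris(tert-butyldimethylsilyloxy)benzaldehyde
Conditions: t-BuMe2SiCl (3.6 equiv), imidazole, DMF, rt
Reagents that add atoms: tert-butyldimethylsilyl chloride CC(C)(C)[Si](C)(C)Cl
Why: Silyl ether formation on the three phenols gives a ring B that is electron-rich for step 3 and can be unmasked by fluoride later; no stereocentre is formed.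

Step 2
Reactants: 2 3,4,5-tris(tert-butyldimethylsilyloxy)benzaldehyde
Product: 3 rac-1-[3,4,5-tris(tert-butyldimethylsilyloxy)phenyl]prop-2-en-1-ol
Conditions: CH2=CHMgBr (1.3 equiv), THF, −78 → 0 °C; aq NH4Cl
Reagents that add atoms: vinylmagnesium bromide C=C[Mg]Br
Why: Grignard 1,2-addition to the aldehyde gives the aryl allyl alcohol; its stereocentre is racemic and is erased in step 3.

Step 3
Reactants: 3 rac-1-[3,4,5-tris(tert-butyldimethylsilyloxy)phenyl]prop-2-en-1-ol; 4 3,5-bis(benzyloxy)phenol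
Product: 6 3,5-bis(benzyloxy)-2-{(E)-3-[3,4,5-tris(tert-butyldimethylsilyloxy)phenyl]prop-2-en-1-yl}phenyl acetate, via free phenol 5 (not isolated)
Conditions: 4 (1.5 equiv), p-toluenesulfonic acid (5 mol%), (CF3)2CHOH/CH2Cl2, 0 °C; then Ac2O, pyridine, 4-(dimethylamino)pyridine (cat.), rt
Reagents that add atoms: acetic anhydride CC(=O)OC(C)=O
Why: Acid-catalysed dehydrative Friedel–Crafts allylation through the aryl-stabilised allyl cation alkylates the phenol ortho to OH at the unhindered allyl terminus and should give the conjugated E-alkene (C4–C4a bond), and O-acetylation then masks the phenol against the oxidant of step 4.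

Step 4
Reactants: 6 3,5-bis(benzyloxy)-2-{(E)-3-[3,4,5-tris(tert-butyldimethylsilyloxy)phenyl]prop-2-en-1-yl}phenyl acetate
Product: 7 3,5-bis(benzyloxy)-2-{[(2R,3R)-3-[3,4,5-tris(tert-butyldimethylsilyloxy)phenyl]oxiran-2-yl]methyl}phenyl acetate
Conditions: 1,2:4,5-di-O-isopropylidene-β-D-erythro-2,3-hexodiulo-2,6-pyranose (0.3 equiv), KHSO5 (as 2KHSO5·KHSO4·K2SO4), K2CO3, Bu4NHSO4, MeCN/CH2(OMe)2/aq Na2B4O7 buffer, 0 °C
Reagents that add atoms: potassium peroxymonosulfate [K+].[O-]S(=O)(=O)OO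
Why: Shi asymmetric epoxidation of a trans-disubstituted styrene by the chiral dioxirane (spiro transition state) should set both epoxide carbons as R under catalyst control.

Step 5
Reactants: 7 3,5-bis(benzyloxy)-2-{[(2R,3R)-3-[3,4,5-tris(tert-butyldimethylsilyloxy)phenyl]oxiran-2-yl]methyl}phenyl acetate
Product: 9 (R)-[(2S)-4,6-bis(benzyloxy)-2,3-dihydro-1-benzofuran-2-yl][3,4,5-tris(tert-butyldimethylsilyloxy)phenyl]methanol, via epoxy phenol 8 (not isolated)
Conditions: K2CO3 (1.2 equiv), MeOH/THF, −10 → 0 °C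
Reagents that add atoms: none
Why: Methanolysis of the aryl acetate frees the phenolate, which opens the epoxide at the non-benzylic carbon in a Baldwin-favoured 5-exo-tet SN2 step (the classical base-mediated route to 2-(α-hydroxybenzyl)dihydrobenzofurans); the ring carbon is inverted to S and the carbinol carbon keeps R.

Step 6
Reactants: 9 (R)-[(2S)-4,6-bis(benzyloxy)-2,3-dihydro-1-benzofuran-2-yl][3,4,5-tris(tert-butyldimethylsilyloxy)phenyl]methanol
Product: 10 [(2S)-4,6-bis(benzyloxy)-2,3-dihydro-1-benzofuran-2-yl][3,4,5-tris(tert-butyldimethylsilyloxy)phenyl]methanone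
Conditions: Dess–Martin periodinane, pyridine, CH2Cl2, 0 °C → rt
Reagents that add atoms: none
Why: Dess–Martin oxidation of the secondary benzylic alcohol under buffered, non-enolising conditions removes the wrongly configured carbinol centre while the α-aryloxy ring stereocentre is kept.

Step 7
Reactants: 10 [(2S)-4,6-bis(benzyloxy)-2,3-dihydro-1-benzofuran-2-yl][3,4,5-tris(tert-butyldimethylsilyloxy)phenyl]methanone
Product: 11 (S)-[(2S)-4,6-bis(benzyloxy)-2,3-dihydro-1-benzofuran-2-yl][3,4,5-tris(tert-butyldimethylsilyloxy)phenyl]methanol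
Conditions: LiBH(s-Bu)3, THF, −78 °C; aq NH4Cl
Reagents that add atoms: none
Why: Non-chelating Felkin–Anh reduction of the α-aryloxy ketone by the bulky hydride, which attacks anti to the C–O1 bond past the small hydrogen, should give the syn (S,S) carbinol needed for a cis oxiranium ion.

Step 8
Reactants: 11 (S)-[(2S)-4,6-bis(benzyloxy)-2,3-dihydro-1-benzofuran-2-yl][3,4,5-tris(tert-butyldimethylsilyloxy)phenyl]methanol
Product: 13 (S)-[(2S)-4,6-bis(benzyloxy)-2,3-dihydro-1-benzofuran-2-yl]{3,4,5-tris[(benzyloxycarbonyl)oxy]phenyl}methanol, via triphenol 12 (not isolated)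
Conditions: HF·pyridine, pyridine/THF, 0 °C → rt (argon); then BnOCOCl (3.6 equiv), −20 → 0 °C
Reagents that add atoms: benzyl chloroformate O=C(Cl)OCc1ccccc1
Why: Fluoride desilylation followed by chemoselective carbonate formation on the three phenols (far more reactive toward the chloroformate than the hindered secondary alcohol in the absence of an acylation catalyst) turns ring B into an electron-poor, hydrogenolysable tris(benzyl carbonate) without touching either stereocentre.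

Step 9
Reactants: 13 (S)-[(2S)-4,6-bis(benzyloxy)-2,3-dihydro-1-benzofuran-2-yl]{3,4,5-tris[(benzyloxycarbonyl)oxy]phenyl}methanol
Product: 14 (S)-[(2S)-4,6-bis(benzyloxy)-2,3-dihydro-1-benzofuran-2-yl]{3,4,5-tris[(benzyloxycarbonyl)oxy]phenyl}methyl chloromethanesulfonate
Conditions: ClCH2SO2Cl (1.5 equiv), pyridine, CH2Cl2, 0 °C
Reagents that add atoms: chloromethanesulfonyl chloride ClCS(Cl)(=O)=O
Why: O-Sulfonylation proceeds with retention at carbon and gives a good leaving group that the electron-poor ring B keeps from ionising spontaneously.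

Step 10
Reactants: 14 (S)-[(2S)-4,6-bis(benzyloxy)-2,3-dihydro-1-benzofuran-2-yl]{3,4,5-tris[(benzyloxycarbonyl)oxy]phenyl}methyl chloromethanesulfonate; 15 3,4,5-tris(benzyloxy)benzoic acid
Product: 17 (2R,3R)-5,7-bis(benzyloxy)-2-{3,4,5-tris[(benzyloxycarbonyl)oxy]phenyl}chroman-3-yl 3,4,5-tris(benzyloxy)benzoate, via oxiranium ion 16 (not isolated)
Conditions: 15 (3 equiv), Zn(OTf)2 (1.5 equiv), 2,6-lutidine (3 equiv), 1,4-dioxane, 60 °C
Reagents that add atoms: none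
Why: Proposed new method: O1 displaces the benzylic chloromethanesulfonate at C2 from the rear (3-exo-tet closure, inversion at C2) to give the cis-fused oxiranium ion 16, and the zinc carboxylate of 15 opens it by SN2 attack at the ring-fusion carbon C3 (inversion), so that the five-membered ring (O1, C3, C4, C4a, C8a) becomes ring C (O1, C2, C3, C4, C4a, C8a) with the galloyl ester delivered to C3. The closest known reaction type is the zinc-carboxylate-mediated ring expansion of 2-(1-sulfonyloxyalkyl)tetrahydrofurans to 3-acyloxytetrahydropyrans through bicyclic oxiranium ions; an aryl ether oxygen with a benzylic terminus has not been used in this direction. Both stereocentres follow stereospecifically from double inversion: the (S) carbinol carbon becomes (2R), the (S) ring carbon becomes (3R), and the syn relationship of 14 becomes the 2,3-cis arrangement. The step needs attack at C3 and not at benzylic C2 or directly on the sulfonate, and it must avoid a free benzylic cation. The three carbonate groups make ring B electron-poor, so ionisation requires O1 participation and C2 is a poor site of opening; the zinc carboxylate is only weakly nucleophilic, and strain relief favours the six-membered ring. Participation of ring A at C3 is excluded because C4a is held syn to the breaking C3–O1 bond in the bicyclic ion.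

Step 11
Reactants: 17 (2R,3R)-5,7-bis(benzyloxy)-2-{3,4,5-tris[(benzyloxycarbonyl)oxy]phenyl}chroman-3-yl 3,4,5-tris(benzyloxy)benzoate
Product: 18 (2R,3R,4S)-5,7-bis(benzyloxy)-4-(2-ethoxyethoxy)-2-{3,4,5-tris[(benzyloxycarbonyl)oxy]phenyl}chroman-3-yl 3,4,5-tris(benzyloxy)benzoate
Conditions: DDQ (2 equiv), 2-ethoxyethanol (5 equiv), CH2Cl2, rt
Reagents that add atoms: 2-ethoxyethanol CCOCCO
Why: DDQ benzylic oxidation abstracts hydride from C4 (activated by ring A; C2 is protected by the electron-poor ring B) and the alcohol traps the flavan-4-yl cation anti to the 3-O-galloyl group, giving the 4β (4S) ether.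

Step 12
Reactants: 19 (+)-catechin
Product: 20 5,7,3',4'-tetra-O-benzyl-(+)-catechin
Conditions: BnBr (4.4 equiv), K2CO3, DMF, −10 °C → rt
Reagents that add atoms: benzyl bromide BrCc1ccccc1
Why: Williamson benzylation of the four phenols leaves the less acidic secondary 3-OH free; the (2R,3S) centres come from the chiral pool.

Step 13
Reactants: 20 5,7,3',4'-tetra-O-benzyl-(+)-catechin; 15 3,4,5-tris(benzyloxy)benzoic acid
Product: 21 5,7,3',4'-tetra-O-benzyl-(+)-catechin 3-O-[3,4,5-tris(benzyloxy)benzoate]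
Conditions: N,N'-dicyclohexylcarbodiimide, 4-(dimethylamino)pyridine, CH2Cl2, rt
Reagents that add atoms: none
Why: Steglich esterification acylates the equatorial 3-OH without affecting the stereocentres.

Step 14
Reactants: 18 (2R,3R,4S)-5,7-bis(benzyloxy)-4-(2-ethoxyethoxy)-2-{3,4,5-tris[(benzyloxycarbonyl)oxy]phenyl}chroman-3-yl 3,4,5-tris(benzyloxy)benzoate; 21 5,7,3',4'-tetra-O-benzyl-(+)-catechin 3-O-[3,4,5-tris(benzyloxy)benzoate]
Product: 22 protected dimer: 5,7-di-O-benzyl-3',4',5'-tris-O-Cbz-3-O-[3,4,5-tris(benzyloxy)benzoyl]epigallocatechin-(4β→8)-5,7,3',4'-tetra-O-benzyl-3-O-[3,4,5-tris(benzyloxy)benzoyl]catechin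
Conditions: 21 (3 equiv), Me3SiOTf (0.5 equiv), CH2Cl2, −40 °C; aq NaHCO3
Reagents that add atoms: none
Why: Lewis-acid ionisation of the 4-alkoxy group gives the flavan-4-yl cation, which undergoes Friedel–Crafts attack by C8 of the excess nucleophile on the face anti to the axial 3-O-galloyl group (acyloxy participation on the α face), setting the 4β linkage; the excess of 21 suppresses self-condensation.

Step 15
Reactants: 23 (−)-epicatechin
Product: 24 5,7,3',4'-tetra-O-benzyl-(−)-epicatechin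
Conditions: BnBr (4.4 equiv), K2CO3, DMF, −10 °C → rt
Reagents that add atoms: benzyl bromide BrCc1ccccc1
Why: Williamson benzylation of the four phenols leaves the 3-OH free; the (2R,3R) centres come from the chiral pool.

Step 16
Reactants: 24 5,7,3',4'-tetra-O-benzyl-(−)-epicatechin
Product: 25 8-bromo-5,7,3',4'-tetra-O-benzyl-(−)-epicatechin
Conditions: N-bromosuccinimide (1.05 equiv), CH2Cl2, −40 → 0 °C
Reagents that add atoms: N-bromosuccinimide O=C1CCC(=O)N1Br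
Why: Electrophilic aromatic bromination takes place at C8, the most nucleophilic position of ring A, and caps the site at which this unit could otherwise self-condense.

Step 17
Reactants: 25 8-bromo-5,7,3',4'-tetra-O-benzyl-(−)-epicatechin
Product: 26 (2R,3R,4S)-8-bromo-4-(2-ethoxyethoxy)-5,7,3',4'-tetra-O-benzylepicatechin
Conditions: DDQ (2 equiv), 2-ethoxyethanol (5 equiv), CH2Cl2, rt
Reagents that add atoms: 2-ethoxyethanol CCOCCO
Why: DDQ benzylic oxidation at C4 followed by alcohol capture anti to the axial 3-OH should give the 4β (4S) ether.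

Step 18
Reactants: 26 (2R,3R,4S)-8-bromo-4-(2-ethoxyethoxy)-5,7,3',4'-tetra-O-benzylepicatechin; 15 3,4,5-tris(benzyloxy)benzoic acid
Product: 27 (2R,3R,4S)-8-bromo-4-(2-ethoxyethoxy)-5,7,3',4'-tetra-O-benzylepicatechin 3-O-[3,4,5-tris(benzyloxy)benzoate]
Conditions: N,N'-dicyclohexylcarbodiimide, 4-(dimethylamino)pyridine, CH2Cl2, rt
Reagents that add atoms: none
Why: Steglich esterification acylates the axial 3-OH while the 4-alkoxy group is stable to the neutral conditions.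

Step 19
Reactants: 27 (2R,3R,4S)-8-bromo-4-(2-ethoxyethoxy)-5,7,3',4'-tetra-O-benzylepicatechin 3-O-[3,4,5-tris(benzyloxy)benzoate]; 22 protected dimer
Product: 28 protected trimer: 8-bromo-5,7,3',4'-tetra-O-benzyl-3-O-[3,4,5-tris(benzyloxy)benzoyl]epicatechin-(4β→8)-5,7-di-O-benzyl-3',4',5'-tris-O-Cbz-3-O-[3,4,5-tris(benzyloxy)benzoyl]epigallocatechin-(4β→8)-5,7,3',4'-tetra-O-benzyl-3-O-[3,4,5-tris(benzyloxy)benzoyl]catechin
Conditions: 27 (1.1 equiv), Me3SiOTf (0.5 equiv), CH2Cl2, −40 °C; aq NaHCO3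
Reagents that add atoms: none
Why: The same Lewis-acid Friedel–Crafts coupling joins the bromine-capped flavan-4-yl cation (which cannot self-condense) to C8 of the epigallocatechin unit of 22, the most accessible free position of the dimer, anti to the 3-O-galloyl group to give the second 4β linkage.

Step 20
Reactants: 28 protected trimer
Product: 29 epicatechin 3-O-gallate-(4β→8)-epigallocatechin 3-O-gallate-(4β→8)-catechin 3-O-gallate (the target)
Conditions: H2 (1 atm), Pd(OH)2 on carbon, Et3N (1.2 equiv), THF/MeOH/H2O, rt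
Reagents that add atoms: none
Why: Catalytic hydrogenolysis cleaves the nineteen benzyl ethers, the three benzyl carbonates (with loss of CO2) and the aryl bromide in one operation, while the gallate esters, the interflavan bonds and all stereocentres are untouched.

**Compound list**
1 | 3,4,5-trihydroxybenzaldehyde | O=Cc1cc(O)c(O)c(O)c1 | starting material
2 | 3,4,5-tris(tert-butyldimethylsilyloxy)benzaldehyde | O=Cc1cc(O[Si](C)(C)C(C)(C)C)c(O[Si](C)(C)C(C)(C)C)c(O[Si](C)(C)C(C)(C)C)c1 | intermediate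
3 | rac-1-[3,4,5-tris(tert-butyldimethylsilyloxy)phenyl]prop-2-en-1-ol | C=CC(O)c1cc(O[Si](C)(C)C(C)(C)C)c(O[Si](C)(C)C(C)(C)C)c(O[Si](C)(C)C(C)(C)C)c1 | intermediate
4 | 3,5-bis(benzyloxy)phenol | Oc1cc(OCc2ccccc2)cc(OCc2ccccc2)c1 | starting material
5 | 3,5-bis(benzyloxy)-2-{(E)-3-[3,4,5-tris(TBS-oxy)phenyl]prop-2-en-1-yl}phenol (not isolated) | Oc1cc(OCc2ccccc2)cc(OCc2ccccc2)c1C/C=C/c1cc(O[Si](C)(C)C(C)(C)C)c(O[Si](C)(C)C(C)(C)C)c(O[Si](C)(C)C(C)(C)C)c1 | intermediate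
6 | 3,5-bis(benzyloxy)-2-{(E)-3-[3,4,5-tris(TBS-oxy)phenyl]prop-2-en-1-yl}phenyl acetate | CC(=O)Oc1cc(OCc2ccccc2)cc(OCc2ccccc2)c1C/C=C/c1cc(O[Si](C)(C)C(C)(C)C)c(O[Si](C)(C)C(C)(C)C)c(O[Si](C)(C)C(C)(C)C)c1 | intermediate
7 | 3,5-bis(benzyloxy)-2-{[(2R,3R)-3-[3,4,5-tris(TBS-oxy)phenyl]oxiran-2-yl]methyl}phenyl acetate | CC(=O)Oc1cc(OCc2ccccc2)cc(OCc2ccccc2)c1C[C@H]1O[C@@H]1c1cc(O[Si](C)(C)C(C)(C)C)c(O[Si](C)(C)C(C)(C)C)c(O[Si](C)(C)C(C)(C)C)c1 | intermediate
8 | 3,5-bis(benzyloxy)-2-{[(2R,3R)-3-[3,4,5-tris(TBS-oxy)phenyl]oxiran-2-yl]methyl}phenol (not isolated) | Oc1cc(OCc2ccccc2)cc(OCc2ccccc2)c1C[C@H]1O[C@@H]1c1cc(O[Si](C)(C)C(C)(C)C)c(O[Si](C)(C)C(C)(C)C)c(O[Si](C)(C)C(C)(C)C)c1 | intermediate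
9 | (R)-[(2S)-4,6-bis(benzyloxy)-2,3-dihydro-1-benzofuran-2-yl][3,4,5-tris(TBS-oxy)phenyl]methanol (anti) | O[C@H](c1cc(O[Si](C)(C)C(C)(C)C)c(O[Si](C)(C)C(C)(C)C)c(O[Si](C)(C)C(C)(C)C)c1)[C@@H]1Cc2c(OCc3ccccc3)cc(OCc3ccccc3)cc2O1 | intermediate
10 | [(2S)-4,6-bis(benzyloxy)-2,3-dihydro-1-benzofuran-2-yl][3,4,5-tris(TBS-oxy)phenyl]methanone | O=C(c1cc(O[Si](C)(C)C(C)(C)C)c(O[Si](C)(C)C(C)(C)C)c(O[Si](C)(C)C(C)(C)C)c1)[C@@H]1Cc2c(OCc3ccccc3)cc(OCc3ccccc3)cc2O1 | intermediate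
11 | (S)-[(2S)-4,6-bis(benzyloxy)-2,3-dihydro-1-benzofuran-2-yl][3,4,5-tris(TBS-oxy)phenyl]methanol (syn) | O[C@@H](c1cc(O[Si](C)(C)C(C)(C)C)c(O[Si](C)(C)C(C)(C)C)c(O[Si](C)(C)C(C)(C)C)c1)[C@@H]1Cc2c(OCc3ccccc3)cc(OCc3ccccc3)cc2O1 | intermediate
12 | (S)-[(2S)-4,6-bis(benzyloxy)-2,3-dihydro-1-benzofuran-2-yl](3,4,5-trihydroxyphenyl)methanol (not isolated) | O[C@@H](c1cc(O)c(O)c(O)c1)[C@@H]1Cc2c(OCc3ccccc3)cc(OCc3ccccc3)cc2O1 | intermediate
13 | (S)-[(2S)-4,6-bis(benzyloxy)-2,3-dihydro-1-benzofuran-2-yl]{3,4,5-tris[(benzyloxycarbonyl)oxy]phenyl}methanol | O[C@@H](c1cc(OC(=O)OCc2ccccc2)c(OC(=O)OCc2ccccc2)c(OC(=O)OCc2ccccc2)c1)[C@@H]1Cc2c(OCc3ccccc3)cc(OCc3ccccc3)cc2O1 | intermediate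
14 | (S)-[(2S)-4,6-bis(benzyloxy)-2,3-dihydro-1-benzofuran-2-yl]{3,4,5-tris[(benzyloxycarbonyl)oxy]phenyl}methyl chloromethanesulfonate | ClCS(=O)(=O)O[C@@H](c1cc(OC(=O)OCc2ccccc2)c(OC(=O)OCc2ccccc2)c(OC(=O)OCc2ccccc2)c1)[C@@H]1Cc2c(OCc3ccccc3)cc(OCc3ccccc3)cc2O1 | intermediate
15 | 3,4,5-tris(benzyloxy)benzoic acid | OC(=O)c1cc(OCc2ccccc2)c(OCc2ccccc2)c(OCc2ccccc2)c1 | starting material
16 | cis-fused oxiranium ion (O1 bonded to C2, C3 and C8a) as its chloromethanesulfonate (not isolated) | O=C(OCc1ccccc1)Oc1cc(cc(OC(=O)OCc2ccccc2)c1OC(=O)OCc1ccccc1)[C@@H]1[C@@H]2Cc3c(OCc4ccccc4)cc(OCc4ccccc4)cc3[O+]12.[O-]S(=O)(=O)CCl | intermediate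
17 | (2R,3R)-5,7-bis(benzyloxy)-2-{3,4,5-tris[(benzyloxycarbonyl)oxy]phenyl}chroman-3-yl 3,4,5-tris(benzyloxy)benzoate | O=C(O[C@@H]1Cc2c(OCc3ccccc3)cc(OCc3ccccc3)cc2O[C@@H]1c1cc(OC(=O)OCc2ccccc2)c(OC(=O)OCc2ccccc2)c(OC(=O)OCc2ccccc2)c1)c1cc(OCc2ccccc2)c(OCc2ccccc2)c(OCc2ccccc2)c1 | intermediate
18 | (2R,3R,4S)-5,7-bis(benzyloxy)-4-(2-ethoxyethoxy)-2-{3,4,5-tris[(benzyloxycarbonyl)oxy]phenyl}chroman-3-yl 3,4,5-tris(benzyloxy)benzoate | O=C(O[C@@H]1[C@@H](OCCOCC)c2c(OCc3ccccc3)cc(OCc3ccccc3)cc2O[C@@H]1c1cc(OC(=O)OCc2ccccc2)c(OC(=O)OCc2ccccc2)c(OC(=O)OCc2ccccc2)c1)c1cc(OCc2ccccc2)c(OCc2ccccc2)c(OCc2ccccc2)c1 | intermediate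
19 | (+)-catechin | O[C@H]1Cc2c(O)cc(O)cc2O[C@@H]1c1ccc(O)c(O)c1 | starting material
20 | 5,7,3',4'-tetra-O-benzyl-(+)-catechin | O[C@H]1Cc2c(OCc3ccccc3)cc(OCc3ccccc3)cc2O[C@@H]1c1ccc(OCc2ccccc2)c(OCc2ccccc2)c1 | intermediate
21 | 5,7,3',4'-tetra-O-benzyl-(+)-catechin 3-O-[3,4,5-tris(benzyloxy)benzoate] | O=C(O[C@H]1Cc2c(OCc3ccccc3)cc(OCc3ccccc3)cc2O[C@@H]1c1ccc(OCc2ccccc2)c(OCc2ccccc2)c1)c1cc(OCc2ccccc2)c(OCc2ccccc2)c(OCc2ccccc2)c1 | intermediate
22 | protected dimer, epigallocatechin unit (4β→8) catechin unit | O=C(O[C@@H]1[C@@H](c2c(OCc5ccccc5)cc(OCc5ccccc5)c3c2O[C@H](c2ccc(OCc5ccccc5)c(OCc5ccccc5)c2)[C@@H](OC(=O)c2cc(OCc5ccccc5)c(OCc5ccccc5)c(OCc5ccccc5)c2)C3)c2c(OCc5ccccc5)cc(OCc5ccccc5)cc2O[C@@H]1c1cc(OC(=O)OCc5ccccc5)c(OC(=O)OCc5ccccc5)c(OC(=O)OCc5ccccc5)c1)c1cc(OCc5ccccc5)c(OCc5ccccc5)c(OCc5ccccc5)c1 | intermediate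
23 | (−)-epicatechin | O[C@@H]1Cc2c(O)cc(O)cc2O[C@@H]1c1ccc(O)c(O)c1 | starting material
24 | 5,7,3',4'-tetra-O-benzyl-(−)-epicatechin | O[C@@H]1Cc2c(OCc3ccccc3)cc(OCc3ccccc3)cc2O[C@@H]1c1ccc(OCc2ccccc2)c(OCc2ccccc2)c1 | intermediate
25 | 8-bromo-5,7,3',4'-tetra-O-benzyl-(−)-epicatechin | O[C@@H]1Cc2c(OCc3ccccc3)cc(OCc3ccccc3)c(Br)c2O[C@@H]1c1ccc(OCc2ccccc2)c(OCc2ccccc2)c1 | intermediate
26 | (2R,3R,4S)-8-bromo-4-(2-ethoxyethoxy)-5,7,3',4'-tetra-O-benzylepicatechin | O[C@@H]1[C@@H](OCCOCC)c2c(OCc3ccccc3)cc(OCc3ccccc3)c(Br)c2O[C@@H]1c1ccc(OCc2ccccc2)c(OCc2ccccc2)c1 | intermediate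
27 | (2R,3R,4S)-8-bromo-4-(2-ethoxyethoxy)-5,7,3',4'-tetra-O-benzylepicatechin 3-O-[3,4,5-tris(benzyloxy)benzoate] | O=C(O[C@@H]1[C@@H](OCCOCC)c2c(OCc3ccccc3)cc(OCc3ccccc3)c(Br)c2O[C@@H]1c1ccc(OCc2ccccc2)c(OCc2ccccc2)c1)c1cc(OCc2ccccc2)c(OCc2ccccc2)c(OCc2ccccc2)c1 | intermediate
28 | protected trimer, 8-bromo epicatechin unit (4β→8) epigallocatechin unit (4β→8) catechin unit | O=C(O[C@@H]1[C@@H](c2c(OCc5ccccc5)cc(OCc5ccccc5)c3c2O[C@H](c2ccc(OCc5ccccc5)c(OCc5ccccc5)c2)[C@@H](OC(=O)c2cc(OCc5ccccc5)c(OCc5ccccc5)c(OCc5ccccc5)c2)C3)c2c(OCc5ccccc5)cc(OCc5ccccc5)c([C@H]3c4c(OCc5ccccc5)cc(OCc5ccccc5)c(Br)c4O[C@H](c4ccc(OCc5ccccc5)c(OCc5ccccc5)c4)[C@@H]3OC(=O)c3cc(OCc5ccccc5)c(OCc5ccccc5)c(OCc5ccccc5)c3)c2O[C@@H]1c1cc(OC(=O)OCc5ccccc5)c(OC(=O)OCc5ccccc5)c(OC(=O)OCc5ccccc5)c1)c1cc(OCc5ccccc5)c(OCc5ccccc5)c(OCc5ccccc5)c1 | intermediate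
29 | epicatechin 3-O-gallate-(4β→8)-epigallocatechin 3-O-gallate-(4β→8)-catechin 3-O-gallate | O=C(O[C@@H]1[C@@H](c2c(O)cc(O)c3c2O[C@H](c2ccc(O)c(O)c2)[C@@H](OC(=O)c2cc(O)c(O)c(O)c2)C3)c2c(O)cc(O)c([C@H]3c4c(O)cc(O)cc4O[C@H](c4ccc(O)c(O)c4)[C@@H]3OC(=O)c3cc(O)c(O)c(O)c3)c2O[C@@H]1c1cc(O)c(O)c(O)c1)c1cc(O)c(O)c(O)c1 | target

**Step count and risks**

Total step count: 20. Longest linear sequence: 14 steps (steps 1–11, 14, 19, 20).

Steps most likely to fail:

1. Step 10 (proposed new method). The sulfonate may be displaced directly, or the oxiranium ion may be opened at the benzylic carbon, so that unrearranged five-membered-ring esters form. Stereospecificity may also be lost if a free benzylic cation intervenes.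
Fallback (known chemistry, from 6 back to 17): 6 is epoxidised with the enantiomeric ketone catalyst (1,2:4,5-di-O-isopropylidene-β-L-erythro-2,3-hexodiulo-2,6-pyranose, KHSO5) to 3,5-bis(benzyloxy)-2-{[(2S,3S)-3-[3,4,5-tris(TBS-oxy)phenyl]oxiran-2-yl]methyl}phenyl acetate F1. Hydrazine hydrate in THF at 0 °C frees the epoxy phenol F2. Camphorsulfonic acid in CH2Cl2 then closes it 6-endo at the electron-rich benzylic carbon with inversion (the established epoxide route to 2,3-trans flavan-3-ols), giving (2R,3S)-5,7-bis(benzyloxy)-2-[3,4,5-tris(TBS-oxy)phenyl]chroman-3-ol F3. Dess–Martin oxidation gives the (2R)-chroman-3-one F4. LiBH(s-Bu)3 at −78 °C, attacking opposite the C2 aryl group (the standard trans-to-cis inversion of flavan-3-ols), gives the (2R,3R)-chroman-3-ol F5. HF·pyridine gives 5,7-di-O-benzylepigallocatechin F6, and benzyl chloroformate/pyridine gives its 3',4',5'-tris(benzyl carbonate) F7. Steglich esterification of F7 with 15 (N,N'-dicyclohexylcarbodiimide, 4-(dimethylamino)pyridine) returns to 17.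

2. Step 19. The cation may attack C6 positions of the dimer in competition with C8 of its epigallocatechin unit, and the existing interflavan bond may be cleaved by acid and recombine, which would scramble the oligomer.
Fallback (from 17 and 27 back to 28): the order of bond formation is reversed. 27 is coupled (Me3SiOTf, CH2Cl2, −40 °C) with monomer 17 acting as the nucleophile, which has only one flavan unit to attack, giving the protected 8-bromo epicatechin gallate-(4β→8)-epigallocatechin gallate dimer F8. DDQ/2-ethoxyethanol oxidises the free C4 methylene of its epigallocatechin unit to the 4β-(2-ethoxyethoxy) dimer F9. Me3SiOTf-promoted coupling of F9 with an excess of 21 then gives 28.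

3. Step 3. Alkylation may occur para to the hydroxyl group or twice on the phenol, and the acid may remove silyl groups or add the phenol across the new styrene to give a flavan.
Fallback (from 4 and 2 back to 6): 4 is O-allylated (allyl bromide, K2CO3, acetone) to 1-(allyloxy)-3,5-bis(benzyloxy)benzene F10. Claisen rearrangement (N,N-diethylaniline, 190 °C; both ortho positions are equivalent) gives 2-allyl-3,5-bis(benzyloxy)phenol F11, and acetylation gives 2-allyl-3,5-bis(benzyloxy)phenyl acetate F12. Aldehyde 2 is methylenated (Ph3P=CH2, THF) to 3,4,5-tris(TBS-oxy)styrene F13. Cross-metathesis of F12 with F13 (second-generation Grubbs catalyst, CH2Cl2, 40 °C) gives the E-alkene 6.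

**Further compounds**
F1 | step 10 | 3,5-bis(benzyloxy)-2-{[(2S,3S)-3-[3,4,5-tris(TBS-oxy)phenyl]oxiran-2-yl]methyl}phenyl acetate | CC(=O)Oc1cc(OCc2ccccc2)cc(OCc2ccccc2)c1C[C@@H]1O[C@H]1c1cc(O[Si](C)(C)C(C)(C)C)c(O[Si](C)(C)C(C)(C)C)c(O[Si](C)(C)C(C)(C)C)c1
F2 | step 10 | 3,5-bis(benzyloxy)-2-{[(2S,3S)-3-[3,4,5-tris(TBS-oxy)phenyl]oxiran-2-yl]methyl}phenol | Oc1cc(OCc2ccccc2)cc(OCc2ccccc2)c1C[C@@H]1O[C@H]1c1cc(O[Si](C)(C)C(C)(C)C)c(O[Si](C)(C)C(C)(C)C)c(O[Si](C)(C)C(C)(C)C)c1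
F3 | step 10 | (2R,3S)-5,7-bis(benzyloxy)-2-[3,4,5-tris(TBS-oxy)phenyl]chroman-3-ol | O[C@H]1Cc2c(OCc3ccccc3)cc(OCc3ccccc3)cc2O[C@@H]1c1cc(O[Si](C)(C)C(C)(C)C)c(O[Si](C)(C)C(C)(C)C)c(O[Si](C)(C)C(C)(C)C)c1
F4 | step 10 | (2R)-5,7-bis(benzyloxy)-2-[3,4,5-tris(TBS-oxy)phenyl]chroman-3-one | O=C1Cc2c(OCc3ccccc3)cc(OCc3ccccc3)cc2O[C@@H]1c1cc(O[Si](C)(C)C(C)(C)C)c(O[Si](C)(C)C(C)(C)C)c(O[Si](C)(C)C(C)(C)C)c1
F5 | step 10 | (2R,3R)-5,7-bis(benzyloxy)-2-[3,4,5-tris(TBS-oxy)phenyl]chroman-3-ol | O[C@@H]1Cc2c(OCc3ccccc3)cc(OCc3ccccc3)cc2O[C@@H]1c1cc(O[Si](C)(C)C(C)(C)C)c(O[Si](C)(C)C(C)(C)C)c(O[Si](C)(C)C(C)(C)C)c1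
F6 | step 10 | 5,7-di-O-benzyl-(−)-epigallocatechin | O[C@@H]1Cc2c(OCc3ccccc3)cc(OCc3ccccc3)cc2O[C@@H]1c1cc(O)c(O)c(O)c1
F7 | step 10 | 5,7-di-O-benzyl-3',4',5'-tris-O-(benzyloxycarbonyl)-(−)-epigallocatechin | O[C@@H]1Cc2c(OCc3ccccc3)cc(OCc3ccccc3)cc2O[C@@H]1c1cc(OC(=O)OCc2ccccc2)c(OC(=O)OCc2ccccc2)c(OC(=O)OCc2ccccc2)c1
F8 | step 19 | protected dimer, 8-bromo epicatechin gallate unit (4β→8) epigallocatechin gallate unit | O=C(O[C@@H]1Cc2c(OCc5ccccc5)cc(OCc5ccccc5)c([C@H]3c4c(OCc5ccccc5)cc(OCc5ccccc5)c(Br)c4O[C@H](c4ccc(OCc5ccccc5)c(OCc5ccccc5)c4)[C@@H]3OC(=O)c3cc(OCc5ccccc5)c(OCc5ccccc5)c(OCc5ccccc5)c3)c2O[C@@H]1c1cc(OC(=O)OCc5ccccc5)c(OC(=O)OCc5ccccc5)c(OC(=O)OCc5ccccc5)c1)c1cc(OCc5ccccc5)c(OCc5ccccc5)c(OCc5ccccc5)c1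
F9 | step 19 | the same dimer with a 4β-(2-ethoxyethoxy) group on its epigallocatechin unit | O=C(O[C@@H]1[C@@H](OCCOCC)c2c(OCc5ccccc5)cc(OCc5ccccc5)c([C@H]3c4c(OCc5ccccc5)cc(OCc5ccccc5)c(Br)c4O[C@H](c4ccc(OCc5ccccc5)c(OCc5ccccc5)c4)[C@@H]3OC(=O)c3cc(OCc5ccccc5)c(OCc5ccccc5)c(OCc5ccccc5)c3)c2O[C@@H]1c1cc(OC(=O)OCc5ccccc5)c(OC(=O)OCc5ccccc5)c(OC(=O)OCc5ccccc5)c1)c1cc(OCc5ccccc5)c(OCc5ccccc5)c(OCc5ccccc5)c1
F10 | step 3 | 1-(allyloxy)-3,5-bis(benzyloxy)benzene | C=CCOc1cc(OCc2ccccc2)cc(OCc2ccccc2)c1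
F11 | step 3 | 2-allyl-3,5-bis(benzyloxy)phenol | C=CCc1c(O)cc(OCc2ccccc2)cc1OCc1ccccc1
F12 | step 3 | 2-allyl-3,5-bis(benzyloxy)phenyl acetate | C=CCc1c(OC(C)=O)cc(OCc2ccccc2)cc1OCc1ccccc1
F13 | step 3 | 3,4,5-tris(tert-butyldimethylsilyloxy)styrene | C=Cc1cc(O[Si](C)(C)C(C)(C)C)c(O[Si](C)(C)C(C)(C)C)c(O[Si](C)(C)C(C)(C)C)c1
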